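The route rests on disconnecting the ring-fusion bond C1–C5 (daucane numbering, defined below) back to a C1–C6 bond. This leads to a cis-decalin that carries an all-cis C4,C5,C6-triol. In the key step the C5 mesylate leaves while quaternary C1 shifts from the C6 carbinol to C5. The six-membered ring C1/C6–C10 takes up C5 and becomes the cycloheptane, and the other six-membered ring contracts to the cyclopentane. C6 becomes the ketone, and C5 and the trans fusion are set by inversion. The step exploits the C4(OH)–C5(H)–C6(O) aldol-type triad flanking quaternary C1. The precursor comes from (+)-dihydrocarvone and methyl vinyl ketone, and its retained stereocentre C1 relays all others.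

Key step: step 8

Remark (numbering, one assumption):
- Daucane numbering is kept for every bicyclic compound, also before the rearrangement.
  - C1 = quaternary C bearing the angular CH3; C2 and C3 = CH2.
  - C4 = carbinol C bearing isopropyl; C5 = ring-fusion CH; C6 = CH–O-acyl; C7 = CH2.
  - C8 = C(OH)CH3; C9 = CHOH; C10 = CH2.
- In the decalins C1 is bonded to C6. In the hydroazulenes it is bonded to C5.
- β = the face of the C1 methyl; α = the opposite face.
- Commercial (+)-dihydrocarvone is assumed to be a mixture of C2 epimers. This does not matter, because that centre is enolised in step 1.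

Step 1
Reactants: 1 (+)-dihydrocarvone; 2 methyl vinyl ketone
Product: 4 cis-ketol (cis-decalin-8-one with 6β-OH, 1β-CH3 and 4α-isopropenyl), via Michael diketone 3 (not isolated)
Conditions: KOH (cat.), EtOH–Et2O, −10 to 0 °C; crystallisation
Reagents that add atoms: methyl vinyl ketone (2), C=CC(C)=O
Why: Base-catalysed Michael addition followed by intramolecular aldol addition (the first two stages of a Robinson annulation): the more substituted enolate of 1 is alkylated axially with the isopropenyl group equatorial, which puts the new C1–C10 bond cis to the isopropenyl group and sets C1, and the methyl ketone enolate of 3 then closes on C6=O to the cis-fused ketol, which should crystallise free of minor isomers.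

Step 2
Reactants: 4 cis-ketol
Product: 6 linear dienone (C4=C5–C6=C7–C8=O, isopropyl on C4, 1β-CH3), via isopropenyl enone 5 (not isolated)
Conditions: p-TsOH·H2O (cat.), toluene, reflux, Dean–Stark
Reagents that add atoms: none
Why: Acid-catalysed dehydration of the β-hydroxy ketone gives enone 5, and reversible protonation/deprotonation then walks the isopropenyl double bond into conjugation, the linear dienone being the thermodynamic sink; C4 is deliberately erased and C1 stays as the only stereocentre.

Step 3
Reactants: 6 linear dienone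
Product: 7 6β,7β-epoxy-8-ketone (C4=C5 retained)
Conditions: 30% H2O2, NaOH (cat.), MeOH, 0 °C to rt
Reagents that add atoms: hydrogen peroxide, OO
Why: Weitz–Scheffer nucleophilic epoxidation: hydroperoxide adds 1,4 to C6 and the enolate closes on oxygen, so the electron-richer C4=C5 bond is left alone, and as is usual for angularly methylated octalenones the attack should come mainly from the β face and lead to the cis-decalin-type 6β,7β-epoxide (sets C6).

Step 4
Reactants: 7 6β,7β-epoxy-8-ketone
Product: 8 unsaturated cis-ketol (6β-OH, C4=C5, C8=O)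
Conditions: SmI2 (2.2 equiv), THF–MeOH, −90 °C
Reagents that add atoms: none
Why: Two-electron reduction of an α,β-epoxy ketone with SmI2 breaks only the Cα–O bond (C7–O) via the ketyl and the samarium enolate, so the oxygen stays on C6 with retention and the cold, acid- and base-free medium spares the tertiary allylic aldol.

Step 5
Reactants: 8 unsaturated cis-ketol
Product: 9 enol triflate (C8(OTf)=C9, 6β-OH, C4=C5)
Conditions: LDA (2.2 equiv), THF, −78 °C; PhNTf2, −78 to −20 °C
Reagents that add atoms: N-phenylbis(trifluoromethanesulfonimide), O=S(=O)(N(c1ccccc1)S(=O)(=O)C(F)(F)F)C(F)(F)F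
Why: Kinetic enolisation of the lithium alkoxide–ketone takes place at the open C9 methylene, away from the charged C6–O side, and O-sulfonylation gives the enol triflate, which holds the place of the later C8=C9 methyl alkene in a form too electron-poor to be oxidised in step 6.

Step 6
Reactants: 9 enol triflate
Product: 11 all-cis 4β,5β,6β-triol (4α-isopropyl, enol triflate retained), via osmate ester 10 (not isolated)
Conditions: OsO4 (1.05 equiv), TMEDA, CH2Cl2, −78 °C; then aq. Na2SO3, THF, 50 °C
Reagents that add atoms: osmium tetroxide, O=[Os](=O)(=O)=O; TMEDA, CN(C)CCN(C)C (stays only in 10)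
Why: Hydrogen-bond-directed syn-dihydroxylation with OsO4·TMEDA: the pseudoaxial 6β-OH binds the reagent and delivers it to the convex β face of C4=C5 (the α face is covered by the folded second ring), which sets C4 and C5 in one event, while the enol triflate does not react.

Step 7
Reactants: 11 all-cis triol
Product: 12 5β-mesylate (4β-OH and 6β-OH free)
Conditions: MsCl, Et3N, CH2Cl2, −20 °C
Reagents that add atoms: methanesulfonyl chloride, CS(=O)(=O)Cl
Why: Mesylation through sulfene picks the only secondary hydroxyl (equatorial 5β-OH) and leaves the two tertiary axial hydroxyls free; no stereocentre is touched.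

Step 8
Reactants: 12 5β-mesylate
Product: 13 trans-fused hydroazulenone (4β-OH, 4α-isopropyl, 5α-H, 1β-CH3, C6=O, C8(OTf)=C9)
Conditions: Et3Al (4 equiv), CH2Cl2, −78 to 0 °C; aq. Rochelle salt
Reagents that add atoms: none
Why: Semipinacol (pinacol-type) rearrangement of a vicinal diol monosulfonate, the reaction type long used to turn decalins into hydroazulenes: Et3Al converts both tertiary hydroxyls into aluminium alkoxides and pulls on the mesylate, the O6 lone pair pushes, and C1 migrates from C6 to C5 in concert with C5–O cleavage. No ring is closed end to end; the one suprafacial 1,2-shift makes the C1–C5 bond, which turns ring C1–C6 into the cyclopentane C1–C5 (6→5) and inserts C5 into ring C1/C6–C10 (6→7). In the only low-energy conformer (isopropyl, C5–OMs and C1–CH3 equatorial, O4 and O6 axial) the C6–C1 bond is antiperiplanar to C5–OMs, so C5 is inverted and H5 ends α, trans to the C1 methyl, while C1 migrates with retention and C4 is untouched. The step needs C1 to migrate rather than C7 or C3: C7 is gauche to the leaving group, and of the two antiperiplanar bonds the fully substituted C1 (pushed by O6) carries positive charge far better than the methylene C3 (pushed by O4). Epoxide formation is impossible because both neighbouring oxygens are cis to the mesylate, and the low temperature and the aluminium chelate of the β-alkoxy ketone guard against retro-aldol cleavage and dehydration.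

Step 9
Reactants: 13 hydroazulenone
Product: 14 4β,6α-diol (enol triflate retained)
Conditions: Me4NBH(OAc)3, MeCN–AcOH, −30 to 0 °C
Reagents that add atoms: none
Why: Evans–Saksena reduction: the 4β-hydroxyl exchanges onto boron and delivers hydride intramolecularly to the β face of C6=O, which should give the equatorial 6α-alcohol (sets C6) against the steric bias of the angular methyl.

Step 10
Reactants: 14 4β,6α-diol enol triflate
Product: 15 jaeschkeanadiol (dauc-8-ene-4β,6α-diol)
Conditions: MeMgBr (5 equiv), Fe(acac)3 (10 mol %), THF–NMP, −30 to 0 °C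
Reagents that add atoms: methylmagnesium bromide, C[Mg]Br
Why: Iron-catalysed Kumada-type cross-coupling of an alkenyl triflate with MeMgBr replaces OTf by CH3 without moving the ring alkene, the two hydroxyls being merely deprotonated by excess Grignard reagent.

Step 11
Reactants: 15 jaeschkeanadiol; 16 4-(benzyloxy)benzoic acid
Product: 17 O-benzylferutinin (6α-[4-(benzyloxy)benzoate] of 15)
Conditions: DCC, DMAP, CH2Cl2, rt to 40 °C
Reagents that add atoms: 4-(benzyloxy)benzoic acid (16), O=C(O)c1ccc(OCc2ccccc2)cc1
Why: Steglich esterification acylates the secondary 6α-OH only, since the tertiary 4β-OH is inert under carbodiimide/DMAP conditions.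

Step 12
Reactants: 17 O-benzylferutinin
Product: 19 8β,9α-diol benzyl ether (O-benzyl derivative of the target), via 8α,9α-epoxide 18 (not isolated)
Conditions: mCPBA, NaHCO3 buffer, CH2Cl2, 0 °C; then 0.5 M aq. HClO4 (cat.), THF, 0 °C to rt
Reagents that add atoms: mCPBA, O=C(OO)c1cccc(Cl)c1; water, O
Why: Prilezhaev epoxidation should attack the trisubstituted C8=C9 bond from the α face because the axial C1 methyl and H6 cover the β face, and acid-catalysed hydrolysis opens 18 at the tertiary C8 with inversion, so that 9α-O is kept and 8β-OH is formed (trans-diol, sets C8 and C9); C4 is held equatorial and anti to C6–C7, so the 4-OH cannot reach C8 and does not compete with water.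

Step 13
Reactants: 19 8β,9α-diol benzyl ether
Product: 20 target CNP0197754.1
Conditions: H2 (1 atm), 10% Pd/C, EtOAc–EtOH, rt
Reagents that add atoms: none
Why: Hydrogenolysis of the aryl benzyl ether over Pd/C frees the phenol and touches neither the alkyl benzoate nor the alcohols, and no alkene is left to be reduced.

Compound list
1 | (+)-dihydrocarvone, (2R,5R)-2-methyl-5-(prop-1-en-2-yl)cyclohexan-1-one | CC(=C)[C@H]1CC(=O)[C@H](C)CC1 | starting material
2 | methyl vinyl ketone | C=CC(C)=O | starting material
3 | Michael diketone, 2-methyl-2-(3-oxobutyl)-5-isopropenylcyclohexanone (oxobutyl chain cis to isopropenyl) | CC(=C)[C@H]1CC(=O)[C@@](C)(CCC(C)=O)CC1 | intermediate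
4 | cis-ketol, 8a-hydroxy-4a-methyl-7-(prop-1-en-2-yl)octahydronaphthalen-2(1H)-one (6β-OH, 1β-CH3, 4α-isopropenyl) | CC(=C)[C@H]1C[C@@]2(O)CC(=O)CC[C@@]2(C)CC1 | intermediate
5 | isopropenyl enone, 4a-methyl-7-(prop-1-en-2-yl)-4,4a,5,6,7,8-hexahydronaphthalen-2(3H)-one | CC(=C)[C@H]1CC2=CC(=O)CC[C@@]2(C)CC1 | intermediate
6 | linear dienone, (R)-7-isopropyl-4a-methyl-4,4a,5,6-tetrahydronaphthalen-2(3H)-one | CC(C)C1=CC2=CC(=O)CC[C@@]2(C)CC1 | intermediate
7 | 6β,7β-epoxy-8-ketone | CC(C)C1=C[C@@]23O[C@@H]2C(=O)CC[C@@]3(C)CC1 | intermediate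
8 | unsaturated cis-ketol (6β-OH, C4=C5, C8=O) | CC(C)C1=C[C@@]2(O)CC(=O)CC[C@@]2(C)CC1 | intermediate
9 | enol triflate (C8(OTf)=C9, 6β-OH, C4=C5) | CC(C)C1=C[C@@]2(O)CC(OS(=O)(=O)C(F)(F)F)=CC[C@@]2(C)CC1 | intermediate
10 | 4β,5β-osmate(VI) ester, TMEDA chelate | CC(C)[C@@]1(O3)[C@H](O[Os-2]34(=O)(=O)[N+](C)(C)CC[N+]4(C)C)[C@@]2(O)CC(OS(=O)(=O)C(F)(F)F)=CC[C@@]2(C)CC1 | intermediate
11 | all-cis 4β,5β,6β-triol enol triflate | CC(C)[C@@]1(O)[C@H](O)[C@@]2(O)CC(OS(=O)(=O)C(F)(F)F)=CC[C@@]2(C)CC1 | intermediate
12 | 5β-mesylate of 11 | CC(C)[C@@]1(O)[C@H](OS(C)(=O)=O)[C@@]2(O)CC(OS(=O)(=O)C(F)(F)F)=CC[C@@]2(C)CC1 | intermediate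
13 | trans-hydroazulen-6-one (4β-OH, 5α-H, 1β-CH3, C8(OTf)=C9) | CC(C)[C@]1(O)CC[C@]2(C)CC=C(OS(=O)(=O)C(F)(F)F)CC(=O)[C@H]21 | intermediate
14 | 4β,6α-diol enol triflate | CC(C)[C@]1(O)CC[C@]2(C)CC=C(OS(=O)(=O)C(F)(F)F)C[C@H](O)[C@H]21 | intermediate
15 | jaeschkeanadiol (dauc-8-ene-4β,6α-diol) | CC(C)[C@]1(O)CC[C@]2(C)CC=C(C)C[C@H](O)[C@H]21 | intermediate
16 | 4-(benzyloxy)benzoic acid | O=C(O)c1ccc(OCc2ccccc2)cc1 | starting material
17 | O-benzylferutinin | CC(C)[C@]1(O)CC[C@]2(C)CC=C(C)C[C@H](OC(=O)c3ccc(OCc4ccccc4)cc3)[C@H]21 | intermediate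
18 | 8α,9α-epoxide of 17 | CC(C)[C@]1(O)CC[C@]2(C)C[C@@H]3O[C@]3(C)C[C@H](OC(=O)c3ccc(OCc4ccccc4)cc3)[C@H]21 | intermediate
19 | 8β,9α-diol benzyl ether | CC(C)[C@]1(O)CC[C@]2(C)C[C@H](O)[C@@](C)(O)C[C@H](OC(=O)c3ccc(OCc4ccccc4)cc3)[C@H]21 | intermediate
20 | CNP0197754.1 (4β,8β,9α-trihydroxydaucan-6α-yl 4-hydroxybenzoate) | CC(C)[C@]1(O)CC[C@]2(C)C[C@H](O)[C@@](C)(O)C[C@H](OC(=O)c3ccc(O)cc3)[C@H]21 | target

Total step count: 13. Longest linear sequence: 13.

Steps most likely to fail

1. Step 8.
   - What may go wrong: the C4 alkoxide may push in competition with O6, so that C3 migrates and only the isopropyl-bearing ring contracts. The β-hydroxy ketone may also open by retro-aldol cleavage or lose water once it is formed.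
   - Fallback: it sets out from 12. The less hindered tertiary O4 (O6 sits at the ring fusion next to quaternary C1) is silylated selectively with TESOTf/2,6-lutidine at −78 °C. This gives the 4-O-triethylsilyl mesylate F1. The aluminium-promoted shift then has O6 as its only donor and gives the 4-O-triethylsilyl hydroazulenone F2. The masked β-oxygen of F2 can neither cleave nor eliminate. HF·pyridine in THF brings the material back to the route at 13.

2. Step 3.
   - What may go wrong: hydroperoxide may add slowly to the fully substituted C6. Addition may also go 1,6 to C4, or show poor facial selectivity.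
   - Fallback: it sets out from 6 and replaces the nucleophilic by a hydroxyl-directed electrophilic epoxidation. Luche reduction (axial hydride from the α face) gives the 8β-dienol F3. VO(acac)2/t-BuOOH then epoxidises only the allylic C6=C7 bond, syn to the hydroxyl, to the 6β,7β-epoxy-8β-alcohol F4. Dess–Martin oxidation comes back to the route at 7.

3. Step 5.
   - What may go wrong: the lithium aldolate may open by retro-aldol cleavage before or during enolisation. The tertiary alkoxide may also be sulfonylated and then eliminate.
   - Fallback: it sets out from 8 and removes the alkoxide from the problem. TMS-imidazole gives the 6-O-trimethylsilyl ketone F5. LDA (1.1 equiv) and PhNTf2 give the 6-O-trimethylsilyl enol triflate F6. K2CO3 in MeOH at 0 °C frees the directing hydroxyl and comes back to the route at 9.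

Further compounds
F1 | step 8 | 4-O-triethylsilyl 5β-mesylate | CC(C)[C@@]1(O[Si](CC)(CC)CC)[C@H](OS(C)(=O)=O)[C@@]2(O)CC(OS(=O)(=O)C(F)(F)F)=CC[C@@]2(C)CC1
F2 | step 8 | 4-O-triethylsilyl hydroazulenone | CC(C)[C@]1(O[Si](CC)(CC)CC)CC[C@]2(C)CC=C(OS(=O)(=O)C(F)(F)F)CC(=O)[C@H]21
F3 | step 3 | 8β-dienol | CC(C)C1=CC2=C[C@H](O)CC[C@@]2(C)CC1
F4 | step 3 | 6β,7β-epoxy-8β-alcohol | CC(C)C1=C[C@@]23O[C@@H]2[C@H](O)CC[C@@]3(C)CC1
F5 | step 5 | 6-O-trimethylsilyl ketone | CC(C)C1=C[C@@]2(O[Si](C)(C)C)CC(=O)CC[C@@]2(C)CC1
F6 | step 5 | 6-O-trimethylsilyl enol triflate | CC(C)C1=C[C@@]2(O[Si](C)(C)C)CC(OS(=O)(=O)C(F)(F)F)=CC[C@@]2(C)CC1
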